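**Retrosynthetic overview**

1. Teferin ⇒ (ester C–O) jaeschkeanadiol + O-acetylvanillic acid. Locants used below: C-1 quaternary ring-fusion C–CH3, C-2/C-3 cyclopentane CH2, C-4 i-Pr carbinol C, C-5 ring-fusion CH, C-6 ester CH, C-7 CH2, C-8 olefinic C–CH3, C-9 olefinic CH, C-10 CH2.
2. Jaeschkeanadiol ⇒ C-6/C-7, C-8/C-9 dienol (C-6 oxygen by hydroxyl-directed epoxidation, palladium isomerisation, hydroxyl-directed reduction) ⇒ trans-fused C-4 ketone (i-Pr organocerium addition).
3. C-4 ketone ⇒ achiral bicyclic trienone. The C-1 methyl and the absolute configuration come from CBS reduction, alkoxide-directed cyclopropanation and reductive opening of the cyclopropyl ketone.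
4. Trienone ⇒ aryl diazomethyl ketone by intramolecular Buchner reaction. The cyclopentanone is closed first (carbenoid addition), then the benzene ring is enlarged to the seven-membered ring; no further carbocycle is made afterwards.
5. Enabling feature: C-6, C-7, C-8(CH3), C-9, C-10 and C-1 of the seven-membered ring are the six carbons of a p-tolyl ring (C-1 ipso, C-8 para). The seventh ring atom C-5 lies next to the C-4 carbinol carbon, so C-5 can be the carbenic carbon of a diazomethyl ketone tethered through C-2/C-3.

Key step: step 2

Remark on the chemistry: acids 1 and 16 are taken as commercial; the sense of the CBS reduction is assigned with the olefinic (trienyl) side of the ketone as the large substituent.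

**Route**

Step 1
Reactants: 1 3-(4-methylphenyl)propanoic acid
Product: 3 1-diazo-4-(4-methylphenyl)butan-2-one, via acid chloride 2 (not isolated)
Conditions: (COCl)2, DMF (cat.), CH2Cl2, 0 °C to rt; concentrate; CH2N2 (3 equiv), Et2O, 0 °C
Reagents that add atoms: diazomethane, C=[N+]=[N-]
Why: Acylation of diazomethane by the acid chloride (first stage of the Arndt–Eistert sequence) is the standard entry to terminal α-diazoketones; excess CH2N2 consumes the HCl, and no stereocentre is involved.

Step 2
Reactants: 3 1-diazo-4-(4-methylphenyl)butan-2-one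
Product: 6 6-methyl-3,4-dihydroazulen-1(2H)-one, via norcaradiene 4 (not isolated), via 8aH-trienone 5 (not isolated)
Conditions: Rh2(OAc)4 (1 mol %), CH2Cl2, 40 °C, slow addition of 3; then Et3N (0.2 equiv), rt
Reagents that add atoms: none
Why: Dirhodium tetraacetate converts 3 into an electrophilic rhodium carbenoid that adds to the ipso/ortho π bond of the tolyl ring (intramolecular Buchner reaction) to give norcaradiene 4, whose disrotatory 6π electrocyclic opening breaks the ipso–ortho bond and so enlarges the six-membered arene to the seven-membered cycloheptatriene 5; triethylamine then relays the ring-fusion proton through the extended enolate to the conjugated trienone 6. The closest known reaction type is the rhodium-catalysed cyclisation of 1-diazo-4-arylbutan-2-ones to 3,4-dihydroazulen-1(2H)-ones. The cyclopentanone is closed by attack of the carbenoid carbon on the ipso carbon through the CO–CH2–CH2 tether (a [2+1] addition in a five-membered, exo-type geometry), whereas the seven-membered ring is not closed but arises by ring expansion of the cyclopropane-fused cyclohexadiene. The only stereocentre formed, the ring-fusion CH (C-5), needs no control because the base-mediated isomerisation removes it and 6 is achiral. The step needs chemoselectivity for aromatic cycloaddition over C–H insertion and carbene dimerisation, secured by the tether length (the benzylic C–H could only give a cyclobutanone) and by slow addition at low concentration, and it needs a single regiochemistry, secured by the para methyl group, which makes both ortho positions equivalent and ends up on C-8. Acid is excluded so that 5 does not rearrange to a 2-tetralone.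

Step 3
Reactants: 6 6-methyl-3,4-dihydroazulen-1(2H)-one
Product: 7 (S)-6-methyl-1,2,3,4-tetrahydroazulen-1-ol
Conditions: (R)-2-methyl-CBS-oxazaborolidine (20 mol %), catecholborane (1.5 equiv), toluene, −78 °C; MeOH, then aq. NaOH wash
Reagents that add atoms: none
Why: Corey–Bakshi–Shibata reduction of an α-substituted cyclopentenone: the ketone binds the catalyst boron with the trienyl side as the large group and hydride is delivered within the complex to one carbonyl face, which with the (R)-catalyst should give the (S)-carbinol (1,2-reduction only); this C-4 stereocentre is the source of all later asymmetry.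

Step 4
Reactants: 7 (S)-6-methyl-1,2,3,4-tetrahydroazulen-1-ol
Product: 8 (1S,3aR,8aS)-6-methyl-1,2,3,4-tetrahydro-3a,8a-methanoazulen-1-ol (CH2 bridge cis to OH)
Conditions: Et2Zn (2.2 equiv, added first), CH2I2 (2.2 equiv), CH2Cl2, −10 to 0 °C; aq. NH4Cl
Reagents that add atoms: diiodomethane, ICI
Why: Hydroxyl-directed Simmons–Smith cyclopropanation (Furukawa conditions): the zinc alkoxide delivers the CH2 of the zinc carbenoid to the adjacent tetrasubstituted C-1/C-5 olefin on the face of the C-4 oxygen, which fixes both cyclopropane carbons and thereby the future C-1 configuration; the two remote olefins lack the directing contact and should react far more slowly, and prior alkoxide formation suppresses ionisation of the allylic alcohol.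

Step 5
Reactants: 8 (1S,3aR,8aS)-6-methyl-1,2,3,4-tetrahydro-3a,8a-methanoazulen-1-ol
Product: 9 (3aR,8aS)-6-methyl-3,4-dihydro-3a,8a-methanoazulen-1(2H)-one
Conditions: Dess–Martin periodinane, NaHCO3, CH2Cl2, 0 °C to rt
Reagents that add atoms: none
Why: Dess–Martin oxidation of a secondary cyclopropyl carbinol under buffered, non-acidic conditions; C-5 is quaternary, so nothing can epimerise, and the C-4 stereocentre has already relayed its information to C-1.

Step 6
Reactants: 9 (3aR,8aS)-6-methyl-3,4-dihydro-3a,8a-methanoazulen-1(2H)-one
Product: 11 (3aR,8aR)-3a,6-dimethyl-3,3a,4,8a-tetrahydroazulen-1(2H)-one, via samarium trienolate 10 (not isolated)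
Conditions: SmI2 (2.2 equiv), THF/DMPU, t-BuOH (1 equiv), −78 °C; pH 7 phosphate buffer at −78 °C
Reagents that add atoms: none
Why: Reductive ring opening of an α-cyclopropyl ketone by single-electron transfer: the ketyl cleaves the exocyclic C-5–CH2 bond (the one aligned with the carbonyl π system in a bicyclo[3.1.0]hexan-2-one, the ring-fusion bond lying in its nodal plane), the primary radical is reduced and protonated to the angular CH3 on the face fixed in step 4, and trienolate 10 is protonated kinetically at its α-carbon C-5 from the face opposite to that methyl group, which gives the trans ring fusion.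

Step 7
Reactants: 11 (3aR,8aR)-3a,6-dimethyl-3,3a,4,8a-tetrahydroazulen-1(2H)-one
Product: 12 (1R,3aR,8aR)-3a,6-dimethyl-1-(propan-2-yl)-1,2,3,3a,4,8a-hexahydroazulen-1-ol (OH cis to the angular CH3)
Conditions: i-PrMgCl/CeCl3 (3 equiv each, premixed), THF, −78 °C; aq. NH4Cl
Reagents that add atoms: isopropylmagnesium chloride, CC(C)[Mg]Cl
Why: Organocerium 1,2-addition, chosen because the weakly basic cerium reagent adds to readily enolisable ketones (H-5 is α-keto and allylic) without enolisation or β-hydride reduction; the nucleophile should enter from the face of H-5, anti to the pseudoaxial angular CH3 that is 1,3 to the carbonyl carbon, which places the new OH cis to that methyl group.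

Step 8
Reactants: 12 (1R,3aR,8aR)-3a,6-dimethyl-1-(propan-2-yl)-1,2,3,3a,4,8a-hexahydroazulen-1-ol
Product: 13 C-6/C-7 epoxide of 12 (epoxide oxygen on the face of the tertiary OH)
Conditions: VO(acac)2 (5 mol %), t-BuOOH (1.3 equiv, anhydrous), toluene, 0 °C to rt
Reagents that add atoms: tert-butyl hydroperoxide, CC(C)(C)OO
Why: Vanadium-catalysed hydroxyl-directed epoxidation of a homoallylic alcohol: the vanadate ester of the C-4 OH can reach only the C-6/C-7 olefin, so the more electron-rich C-8/C-9 olefin is spared and oxygen is delivered on the face of the C-4 OH; this epoxide configuration is not carried into the target because C-6 becomes sp2 in step 9.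

Step 9
Reactants: 13 C-6/C-7 epoxide of 12
Product: 14 (3R,3aR,8aR)-3-hydroxy-6,8a-dimethyl-3-(propan-2-yl)-2,3,3a,5,8,8a-hexahydroazulen-4(1H)-one
Conditions: Pd(PPh3)4 (5 mol %), THF, 0 °C to rt
Reagents that add atoms: none
Why: Isomerisation of a 1,3-diene monoepoxide to a β,γ-unsaturated ketone under zerovalent palladium catalysis: ionisation of the allylic C-7–O bond gives a π-allylpalladium alkoxide, hydride transfer from the carbinol carbon C-6 forms the ketone, and reductive elimination returns the hydrogen to C-7, leaving the olefin at C-8/C-9; the neutral conditions should avoid retro-aldol cleavage, epimerisation at C-5 and conjugation of the olefin.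

Step 10
Reactants: 14 (3R,3aR,8aR)-3-hydroxy-6,8a-dimethyl-3-(propan-2-yl)-2,3,3a,5,8,8a-hexahydroazulen-4(1H)-one
Product: 15 jaeschkeanadiol, (3R,3aS,4S,8aR)-6,8a-dimethyl-3-(propan-2-yl)-1,2,3,3a,4,5,8,8a-octahydroazulene-3,4-diol
Conditions: Me4NBH(OAc)3 (5 equiv), MeCN/AcOH (1:1), −30 °C
Reagents that add atoms: none
Why: Hydroxyl-directed reduction of a β-hydroxy ketone (Evans–Saksena type): ligand exchange attaches the borohydride to the C-4 oxygen and hydride is delivered intramolecularly to C-6 on the face of that oxygen, which gives the 1,3-anti diol, that is the C-6 OH on the face of H-5.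

Step 11
Reactants: 15 jaeschkeanadiol; 16 4-acetoxy-3-methoxybenzoic acid
Product: 17 O-acetylteferin, (3R,3aS,4S,8aR)-3-hydroxy-6,8a-dimethyl-3-(propan-2-yl)-1,2,3,3a,4,5,8,8a-octahydroazulen-4-yl 4-acetoxy-3-methoxybenzoate
Conditions: DCC (1.5 equiv), DMAP (0.3 equiv), CH2Cl2, rt
Reagents that add atoms: none
Why: Steglich esterification: the acylpyridinium derived from 16 acylates the secondary C-6 OH while the tertiary C-4 OH is inert; the phenol is masked as its acetate to prevent self-condensation, and no stereocentre is touched.

Step 12
Reactants: 17 O-acetylteferin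
Product: 18 teferin, (3R,3aS,4S,8aR)-3-hydroxy-6,8a-dimethyl-3-(propan-2-yl)-1,2,3,3a,4,5,8,8a-octahydroazulen-4-yl 4-hydroxy-3-methoxybenzoate
Conditions: pyrrolidine (3 equiv), CH2Cl2, 0 °C to rt
Reagents that add atoms: none
Why: Chemoselective aminolysis of the activated aryl acetate in the presence of the hindered secondary-alkyl benzoate; no stereocentre is affected.

**Compound list**

1 | 3-(4-methylphenyl)propanoic acid | Cc1ccc(CCC(=O)O)cc1 | starting material
2 | 3-(4-methylphenyl)propanoyl chloride | Cc1ccc(CCC(=O)Cl)cc1 | intermediate
3 | 1-diazo-4-(4-methylphenyl)butan-2-one | Cc1ccc(CCC(=O)C=[N+]=[N-])cc1 | intermediate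
4 | norcaradiene valence isomer of 5 (racemic; cyclopropane made of the carbenic, ipso and one ortho carbon, fused to the cyclopentanone) | O=C1CCC23C=CC(C)=CC2C13 | intermediate
5 | 6-methyl-3,8a-dihydroazulen-1(2H)-one (racemic) | O=C1CCC2=CC=C(C)C=CC12 | intermediate
6 | 6-methyl-3,4-dihydroazulen-1(2H)-one | O=C1CCC2=C1C=CC(C)=CC2 | intermediate
7 | (S)-6-methyl-1,2,3,4-tetrahydroazulen-1-ol | O[C@H]1CCC2=C1C=CC(C)=CC2 | intermediate
8 | (1S,3aR,8aS)-6-methyl-1,2,3,4-tetrahydro-3a,8a-methanoazulen-1-ol (CH2 bridge cis to OH) | O[C@H]1CC[C@@]23C[C@@]12C=CC(C)=CC3 | intermediate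
9 | (3aR,8aS)-6-methyl-3,4-dihydro-3a,8a-methanoazulen-1(2H)-one | O=C1CC[C@@]23C[C@@]12C=CC(C)=CC3 | intermediate
10 | samarium trienolate of 11 | I[Sm](I)OC1=C2C=CC(C)=CC[C@@]2(C)CC1 | intermediate
11 | (3aR,8aR)-3a,6-dimethyl-3,3a,4,8a-tetrahydroazulen-1(2H)-one (3a-CH3 and 8a-H on opposite faces) | O=C1CC[C@]2(C)CC=C(C)C=C[C@@H]12 | intermediate
12 | (1R,3aR,8aR)-3a,6-dimethyl-1-(propan-2-yl)-1,2,3,3a,4,8a-hexahydroazulen-1-ol (OH cis to 3a-CH3) | CC(C)[C@]1(O)CC[C@]2(C)CC=C(C)C=C[C@@H]12 | intermediate
13 | C-6/C-7 epoxide of 12 (epoxide oxygen on the face of the tertiary OH) | CC(C)[C@]1(O)CC[C@]2(C)CC=C(C)[C@H]3O[C@H]3[C@@H]12 | intermediate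
14 | (3R,3aR,8aR)-3-hydroxy-6,8a-dimethyl-3-(propan-2-yl)-2,3,3a,5,8,8a-hexahydroazulen-4(1H)-one | CC(C)[C@]1(O)CC[C@]2(C)CC=C(C)CC(=O)[C@@H]12 | intermediate
15 | jaeschkeanadiol, (3R,3aS,4S,8aR)-6,8a-dimethyl-3-(propan-2-yl)-1,2,3,3a,4,5,8,8a-octahydroazulene-3,4-diol | CC(C)[C@]1(O)CC[C@]2(C)CC=C(C)C[C@H](O)[C@@H]12 | intermediate
16 | 4-acetoxy-3-methoxybenzoic acid | CC(=O)Oc1ccc(C(=O)O)cc1OC | starting material
17 | O-acetylteferin | COc1cc(C(=O)O[C@H]2CC(C)=CC[C@@]3(C)CC[C@@](O)(C(C)C)[C@H]23)ccc1OC(C)=O | intermediate
18 | teferin | COc1cc(C(=O)O[C@H]2CC(C)=CC[C@@]3(C)CC[C@@](O)(C(C)C)[C@H]23)ccc1O | target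

**Step count**

Total: 12 steps. Longest linear sequence: 12 steps (1 to 18); 16 is used as purchased.

**Steps most likely to fail, with fallbacks**

Step 9. The π-allylpalladium alkoxide may lose a hydrogen from the ring CH2 next to the allyl terminus (dienol formation) instead of transferring hydride from the carbinol carbon, the olefin may be carried into conjugation with the new ketone, or the tertiary hydroxyl may capture the allyl terminus. The fallback sets out from 13: reductive opening of the alkenyl epoxide with Pd2(dba)3·CHCl3, n-Bu3P and HCO2H/Et3N in dioxane at rt delivers hydride to C-7 of the π-allyl intermediate with the olefin kept at C-8/C-9 and gives the C-6 epimer of the diol, 6-epi-jaeschkeanadiol F1. Buffered Dess–Martin oxidation of its secondary alcohol then gives the ketone, and the route is rejoined at 14.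

Step 6. The ketyl may cleave the ring-fusion cyclopropane bond (ring enlargement), the ketone may be reduced further, or protonation of the trienolate may be unselective (C-5 epimer, conjugated isomers). The fallback sets out from 9 and replaces electron transfer by an ionic homoconjugate opening: Me3SiI in CH2Cl2 at −40 °C attacks the unhindered cyclopropane CH2 in an SN2 manner and gives the trimethylsilyl trienol ether of the iodomethyl ketone F2. Mildly acidic hydrolysis (AcOH/THF/H2O, 0 °C, no free enolate that could reclose the ring) gives the 3a-(iodomethyl) analogue of 11, iodomethyl ketone F3, protonated at C-5 anti to the CH2I group. Radical deiodination (n-Bu3SnH, Et3B/air, toluene, 0 °C) gives the angular methyl group, and the route is rejoined at 11.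

Step 8. The vanadium Lewis acid may open the alkenyl epoxide as it forms (1,4-opening or ether formation with the C-4 OH), or site selectivity between the two olefins may be lost. The fallback sets out from 12 and installs the C-6 oxygen by borylation instead: copper-catalysed protoboration of the cyclic 1,3-diene (CuCl, 1,2-bis(diphenylphosphino)benzene, NaOt-Bu (cat.), B2pin2, MeOH, THF, 0 °C) should add boron to the diene terminus C-6 and hydrogen to C-7, from the face of H-5 because the quaternary carbinol carbon and the angular methyl shield the other face, to give the homoallylic C-6 pinacol boronate F4. Oxidation with NaBO3·4H2O in THF/H2O proceeds with retention, and the route is rejoined at 15, bypassing steps 9 and 10.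

**Further compounds**

F1 | step 9 | 6-epi-jaeschkeanadiol, (3R,3aS,4R,8aR)-6,8a-dimethyl-3-(propan-2-yl)-1,2,3,3a,4,5,8,8a-octahydroazulene-3,4-diol | CC(C)[C@]1(O)CC[C@]2(C)CC=C(C)C[C@@H](O)[C@@H]12
F2 | step 6 | trimethylsilyl trienol ether of the iodomethyl ketone (3a-iodomethyl, configuration as in 10) | C[Si](C)(C)OC1=C2C=CC(C)=CC[C@@]2(CI)CC1
F3 | step 6 | 3a-(iodomethyl)-6-methyl-3,3a,4,8a-tetrahydroazulen-1(2H)-one (trans, spatial arrangement as in 11) | O=C1CC[C@]2(CI)CC=C(C)C=C[C@@H]12
F4 | step 8 | C-6 pinacol boronate corresponding to 15 (boron on the face of H-5) | CC(C)[C@]1(O)CC[C@]2(C)CC=C(C)C[C@H](B3OC(C)(C)C(C)(C)O3)[C@@H]12
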